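**Retrosynthetic overview**
1. The target comes from a 5-bromo-2,3-dihydrobenzofuran by a Mizoroki–Heck reaction at C5 and ester reduction. Br serves as a base-stable placeholder for the side chain.
2. The bromide comes from one anionic [3+2] annulation that makes C2–C3 and O1–C7a together. The C=O of 3,4-dimethoxybenzaldehyde (C2, O1, ring C) is joined to the C3–C3a–C7a edge of a 2-ethylaryl p-tolyl sulfoxide (ring A).
3. Enabling feature: C3 is a benzylic CH on C3a, directly ortho to C7a of ring A, and C2–O1 is the carbonyl of a non-enolisable aldehyde. One (S)-p-tolylsulfinyl group on C7a can therefore acidify and chelate C3, fix its configuration, and then leave from C7a when O1 attacks.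
4. The ethylaryl sulfoxide comes from lateral methylation, preceded by Andersen sulfinylation of an aryl Grignard reagent and Sandmeyer iodination of a commercial aniline.
5. Ring order: rings A and C are bought. Ring B (the dihydrofuran) is the only ring made, in the key step.

Key step: step 4

Assumption: the sense of induction from sulfur to C3 follows the lithium chelate model given in step 4, so (S)-sulfur gives (3S). If experiment shows the opposite sense, the enantiomeric sulfinate from (+)-menthol is used in step 2 and nothing else changes.

**Step 1**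
Reactants: 1 4-bromo-2-methoxy-6-methylaniline
Product: 3 5-bromo-2-iodo-1-methoxy-3-methylbenzene, via arenediazonium chloride 2 (not isolated)
Conditions: NaNO2, aq HCl/MeCN, 0 °C; then aq KI, 0 °C → rt
Reagents that add atoms: potassium iodide, [K+].[I-]
Why: Sandmeyer-type iododediazoniation puts iodine exactly on the future C7a, giving a C–I bond that can later be addressed in the presence of the C–Br bond.

**Step 2**
Reactants: 3 5-bromo-2-iodo-1-methoxy-3-methylbenzene; 4 (1R,2S,5R)-menthyl (S)-p-toluenesulfinate
Product: 6 (S)-4-bromo-2-methoxy-6-methylphenyl p-tolyl sulfoxide, via arylmagnesium chloride 5 (not isolated)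
Conditions: i-PrMgCl, THF, −30 °C; then added to 4, THF, −30 °C → rt; aq NH4Cl
Reagents that add atoms: none
Why: Iodine–magnesium exchange, helped by the ortho methoxy group, is much faster than bromine–magnesium exchange, and the Andersen sulfoxide synthesis displaces mentholate at sulfur with inversion, so the (S)-sulfinate should give the (S)-diaryl sulfoxide as one enantiomer.

**Step 3**
Reactants: 6 (S)-4-bromo-2-methoxy-6-methylphenyl p-tolyl sulfoxide
Product: 8 (S)-4-bromo-2-ethyl-6-methoxyphenyl p-tolyl sulfoxide, via primary benzyllithium 7 (not isolated)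
Conditions: LiN(i-Pr)2, THF, −78 °C; MeI, −78 °C
Reagents that add atoms: iodomethane, CI
Why: In this lateral lithiation the sulfinyl oxygen binds the amide base and directs it to the ortho CH3 group, the chelated benzyllithium is C-methylated, and no carbon stereocentre forms while sulfur stays untouched.

**Step 4**
Reactants: 8 (S)-4-bromo-2-ethyl-6-methoxyphenyl p-tolyl sulfoxide; 9 3,4-dimethoxybenzaldehyde
Product: 12 (2S,3S)-5-bromo-2-(3,4-dimethoxyphenyl)-7-methoxy-3-methyl-2,3-dihydrobenzofuran, via chelated benzyllithium 10 (not isolated), via lithium alkoxide 11 (not isolated)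
Conditions: LiN(i-Pr)2, THF, −78 °C; 9, −78 °C; then DMPU, −78 → 40 °C; MeI quench (traps the sulfenate)
Reagents that add atoms: none
Why: Proposed new method: the amide base, directed by the sulfinyl oxygen, removes a benzylic C3–H of 8 to give the six-membered C–Li···O–S chelate 10, which adds to the carbonyl carbon of 9 (C2–C3 bond), and on warming in THF/DMPU the alkoxide oxygen of 11 attacks C7a through a Meisenheimer-type adduct (or the equivalent alkoxysulfurane) and expels p-toluenesulfenate (O1–C7a bond), so the net event is an anionic [3+2] annulation in which the auxiliary leaves by itself. The closest known reaction type is the anionic tandem of ortho-sulfinyl benzyl carbanions with imines, where C-addition is followed by intramolecular ipso-substitution of the sulfinyl group by the amide nitrogen to give enantiopure 2,3-disubstituted indolines, and the simple addition of such carbanions to aldehydes is also known, so the new element is oxygen as the ring-closing nucleophile. The only ring that closes, ring B, closes by an addition–elimination at C7a that is formally 5-exo-trig with respect to the C7a=C7 bond, with the charge pushed to C7, C5 and C3a, where the sulfinyl group itself and the inductive pull of Br at C5 help. C3 is controlled by sulfur: in the chelate the p-tolyl group stands on the ring face opposite to lithium (the C7 methoxy group blocks its in-plane position), the C3 methyl group points toward C4–H, and the lithium-bound aldehyde is delivered to the lithium face with retention, which for (S)-sulfur gives (3S). C2 is controlled by C3 and the same lithium: the aldehyde oxygen is held on the C7a side of C3 and the dimethoxyphenyl group takes the open sector between C3–H and C3–CH3 rather than the one between CH3 and ring A, which gives (2S), and this is also the epimer that should close faster because aryl and methyl end up trans on ring B. The step needs benzylic deprotonation in preference to attack at C6–H, the tolyl CH3 or C–Br, which precomplexation of the base to S–O at −78 °C secures, and it needs attack of oxygen at C7a only, which the five-membered geometry secures because no other leaving group is within reach.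

**Step 5**
Reactants: 12 (2S,3S)-5-bromo-2-(3,4-dimethoxyphenyl)-7-methoxy-3-methyl-2,3-dihydrobenzofuran; 13 methyl acrylate
Product: 14 methyl (E)-3-[(2S,3S)-2-(3,4-dimethoxyphenyl)-7-methoxy-3-methyl-2,3-dihydrobenzofuran-5-yl]prop-2-enoate
Conditions: Pd(OAc)2, P(o-tol)3, Et3N, DMF, 100 °C
Reagents that add atoms: none
Why: In the Mizoroki–Heck reaction, oxidative addition of zerovalent palladium into the only C–Br bond, insertion at the acrylate β-carbon and syn β-hydride elimination should give the (E)-cinnamate, and the weak amine base leaves C2 and C3 untouched.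

**Step 6**
Reactants: 14 methyl (E)-3-[(2S,3S)-2-(3,4-dimethoxyphenyl)-7-methoxy-3-methyl-2,3-dihydrobenzofuran-5-yl]prop-2-enoate
Product: 15 (E)-3-[(2S,3S)-2-(3,4-dimethoxyphenyl)-7-methoxy-3-methyl-2,3-dihydrobenzofuran-5-yl]prop-2-en-1-ol
Conditions: i-Bu2AlH, CH2Cl2, −78 °C; aq potassium sodium tartrate
Reagents that add atoms: none
Why: 1,2-Reduction of the unsaturated ester by the aluminium hydride at low temperature should give the (E)-allylic alcohol without touching the alkene, the aryl ethers, the benzylic C2–O bond or either stereocentre.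

**Compound list**
1 | 4-bromo-2-methoxy-6-methylaniline | COc1cc(Br)cc(C)c1N | starting material
2 | 4-bromo-2-methoxy-6-methylbenzenediazonium chloride | COc1cc(Br)cc(C)c1[N+]#N.[Cl-] | intermediate
3 | 5-bromo-2-iodo-1-methoxy-3-methylbenzene | COc1cc(Br)cc(C)c1I | intermediate
4 | (1R,2S,5R)-menthyl (S)-p-toluenesulfinate | C[C@@H]1CC[C@H]([C@@H](C1)O[S@](=O)c2ccc(C)cc2)C(C)C | starting material
5 | (4-bromo-2-methoxy-6-methylphenyl)magnesium chloride | COc1cc(Br)cc(C)c1[Mg]Cl | intermediate
6 | (S)-4-bromo-2-methoxy-6-methylphenyl p-tolyl sulfoxide | Cc1cc(Br)cc(OC)c1[S@@](=O)c1ccc(C)cc1 | intermediate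
7 | primary benzyllithium from 6 (CH2Li ortho to sulfinyl, Li bound to S–O) | [CH2-]c1cc(Br)cc(OC)c1[S@@](=O)c1ccc(C)cc1.[Li+] | intermediate
8 | (S)-4-bromo-2-ethyl-6-methoxyphenyl p-tolyl sulfoxide | CCc1cc(Br)cc(OC)c1[S@@](=O)c1ccc(C)cc1 | intermediate
9 | 3,4-dimethoxybenzaldehyde | COc1ccc(C=O)cc1OC | starting material
10 | secondary benzyllithium from 8 (CH(Li)CH3, Li bound to S–O) | C[CH-]c1cc(Br)cc(OC)c1[S@@](=O)c1ccc(C)cc1.[Li+] | intermediate
11 | lithium (1S,2S)-2-{5-bromo-3-methoxy-2-[(S)-p-tolylsulfinyl]phenyl}-1-(3,4-dimethoxyphenyl)propan-1-olate | COc1ccc([C@@H]([O-])[C@@H](C)c2cc(Br)cc(OC)c2[S@@](=O)c2ccc(C)cc2)cc1OC.[Li+] | intermediate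
12 | (2S,3S)-5-bromo-2-(3,4-dimethoxyphenyl)-7-methoxy-3-methyl-2,3-dihydrobenzofuran | COc1ccc([C@H]2Oc3c(OC)cc(Br)cc3[C@@H]2C)cc1OC | intermediate
13 | methyl acrylate | C=CC(=O)OC | starting material
14 | methyl (E)-3-[(2S,3S)-2-(3,4-dimethoxyphenyl)-7-methoxy-3-methyl-2,3-dihydrobenzofuran-5-yl]prop-2-enoate | COc1ccc([C@H]2Oc3c(OC)cc(/C=C/C(=O)OC)cc3[C@@H]2C)cc1OC | intermediate
15 | (E)-3-[(2S,3S)-2-(3,4-dimethoxyphenyl)-7-methoxy-3-methyl-2,3-dihydrobenzofuran-5-yl]prop-2-en-1-ol | COc1ccc([C@H]2Oc3c(OC)cc(/C=C/CO)cc3[C@@H]2C)cc1OC | target

**Total step count:** 6. **Longest linear sequence:** 6 (from 1).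

**Steps most likely to fail**

Step 4 (key step). The lithium alkoxide may stay aggregated and fail to attack C7a, so the sequence stops after C–C bond formation. Facial selectivity at the aldehyde may also be incomplete. The fallback uses known chemistry, makes the same two bonds one after the other, sets out from 8 and comes back at 12. The anion of 8 is added to 9 as above but quenched at −78 °C. The product (1S,2S)-2-{5-bromo-3-methoxy-2-[(S)-p-tolylsulfinyl]phenyl}-1-(3,4-dimethoxyphenyl)propan-1-ol F1 is purified to one diastereomer by chromatography. Sulfoxide–magnesium exchange (excess i-PrMgCl·LiCl, THF, −50 °C, the first equivalent being consumed by the OH group) followed by I2 gives (1S,2S)-2-(5-bromo-2-iodo-3-methoxyphenyl)-1-(3,4-dimethoxyphenyl)propan-1-ol F2. An intramolecular Ullmann-type etherification (CuI, 1,10-phenanthroline, Cs2CO3, toluene, 110 °C), faster at C–I than at C–Br, closes ring B to 12.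

Step 2. The aryl Grignard reagent carries two ortho groups, so substitution at sulfur may be slow. Ligand exchange of the product sulfoxide with unreacted Grignard reagent could then erode enantiopurity. The fallback reverses the roles of the two aryl groups, sets out from 5 and comes back at 6. Grignard reagent 5 is trapped with SO2 to give chloromagnesium 4-bromo-2-methoxy-6-methylbenzenesulfinate F3. SOCl2 converts this to 4-bromo-2-methoxy-6-methylbenzenesulfinyl chloride F4. (−)-Menthol and pyridine then give the menthyl ester as two epimers at sulfur. (1R,2S,5R)-Menthyl (R)-4-bromo-2-methoxy-6-methylbenzenesulfinate F5 is separated by crystallisation or chromatography. Its epimer, (1R,2S,5R)-menthyl (S)-4-bromo-2-methoxy-6-methylbenzenesulfinate F6, is returned to the mixture by HCl-catalysed epimerisation. The unhindered p-TolMgBr then displaces mentholate from F5 with inversion to give 6.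

Step 3. Proton transfer between product and unreacted benzyllithium during the alkylation may cause double methylation together with returned starting sulfoxide. Deprotonation may also stray to C6–H or to the tolyl CH3 group. The fallback brings in the ethyl group before sulfur, sets out from 4 and comes back at 8. Commercial 4-bromo-2-methoxyaniline F7 is iodinated ortho to nitrogen (N-iodosuccinimide, MeCN) to give 4-bromo-2-iodo-6-methoxyaniline F8. A Suzuki–Miyaura alkylation selective for C–I (EtBF3K, Pd(dppf)Cl2, Cs2CO3, THF/H2O, 80 °C) gives 4-bromo-2-ethyl-6-methoxyaniline F9. Sandmeyer iodination under the conditions of step 1 gives 5-bromo-1-ethyl-2-iodo-3-methoxybenzene F10. Iodine–magnesium exchange and reaction with 4 under the conditions of step 2 give 8 directly.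

**Further compounds**
F1 | step 4 | (1S,2S)-2-{5-bromo-3-methoxy-2-[(S)-p-tolylsulfinyl]phenyl}-1-(3,4-dimethoxyphenyl)propan-1-ol | COc1ccc([C@@H](O)[C@@H](C)c2cc(Br)cc(OC)c2[S@@](=O)c2ccc(C)cc2)cc1OC
F2 | step 4 | (1S,2S)-2-(5-bromo-2-iodo-3-methoxyphenyl)-1-(3,4-dimethoxyphenyl)propan-1-ol | COc1ccc([C@@H](O)[C@@H](C)c2cc(Br)cc(OC)c2I)cc1OC
F3 | step 2 | chloromagnesium 4-bromo-2-methoxy-6-methylbenzenesulfinate | COc1cc(Br)cc(C)c1S(=O)[O-].[Mg+2].[Cl-]
F4 | step 2 | 4-bromo-2-methoxy-6-methylbenzenesulfinyl chloride | COc1cc(Br)cc(C)c1S(=O)Cl
F5 | step 2 | (1R,2S,5R)-menthyl (R)-4-bromo-2-methoxy-6-methylbenzenesulfinate | C[C@@H]1CC[C@H]([C@@H](C1)O[S@@](=O)c2c(C)cc(Br)cc2OC)C(C)C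
F6 | step 2 | (1R,2S,5R)-menthyl (S)-4-bromo-2-methoxy-6-methylbenzenesulfinate | C[C@@H]1CC[C@H]([C@@H](C1)O[S@](=O)c2c(C)cc(Br)cc2OC)C(C)C
F7 | step 3 | 4-bromo-2-methoxyaniline | COc1cc(Br)ccc1N
F8 | step 3 | 4-bromo-2-iodo-6-methoxyaniline | COc1cc(Br)cc(I)c1N
F9 | step 3 | 4-bromo-2-ethyl-6-methoxyaniline | CCc1cc(Br)cc(OC)c1N
F10 | step 3 | 5-bromo-1-ethyl-2-iodo-3-methoxybenzene | CCc1cc(Br)cc(OC)c1I
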